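Everything hinges on cutting the C6–CH3 bond: C6 then reverts to a ketone carbon and the dioxane to a 1,4-dicarbonyl array plus H2O2. The step exploits C6 of the 1,2-dioxane ring, the carbon attached to peroxide oxygen O1: loss of a methoxy group there gives a peroxycarbenium ion held inside the cis-fused dioxane–butanolide, whose axial C4 lactone oxygen (1,3) and axial C3 oxygen (1,4) impose a single half-chair and hence a single open face. One operation thus adds the last carbon and creates the fully substituted peroxide stereocentre, although its CH3 and CH2R groups are nearly equal in size. The precursor is the bicyclic 6-methoxy peroxyketal lactone, silylated at the C3 hydroxyl.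

Key step: step 11

Remark: atoms are numbered C1 (lactone carbonyl), C2 (CH2), C3 (hemiketal carbon), C4 (ring-fusion carbon with CH3 and the lactone oxygen), C5 (ring CH2), C6 (peroxide carbon), C7 to C14 (side chain, phenyl on C14), O1 on C6 and O2 on C3. The target is read as 3R,4R,6R,8R,12E, and the closed peroxyhemiketal is assumed to be the stable tautomer of this ring system, for 17 as for the target.

Step 1
Reactants: 1 hex-5-yn-1-ol; 2 benzyl bromide
Product: 4 (E)-5-methyl-7-phenylhept-5-en-1-ol, via alkenylalane 3 (not isolated)
Conditions: Me3Al (3 equiv), Cp2ZrCl2 (0.25 equiv), CH2Cl2, 0 °C to rt; then 2, Pd(PPh3)4 (5 mol %), THF, rt; cold 1 M HCl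
Reagents that add atoms: trimethylaluminium C[Al](C)C
Why: Negishi carboalumination adds CH3 and Al syn across the terminal alkyne (the hydroxyl being carried as its aluminium alkoxide), and the alkenylalane then couples with the benzyl halide under zerovalent palladium catalysis with retention, which fixes the 12E alkene and joins C13 to C14.

Step 2
Reactants: 4 (E)-5-methyl-7-phenylhept-5-en-1-ol; 5 1-(triphenylphosphoranylidene)propan-2-one
Product: 7 (3E,8E)-8-methyl-10-phenyldeca-3,8-dien-2-one, via aldehyde 6 (not isolated)
Conditions: TEMPO (0.1 equiv), PhI(OAc)2 (1.1 equiv), CH2Cl2, rt; then 5 (2 equiv), 40 °C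
Reagents that add atoms: none
Why: The oxoammonium oxidation stops at the aldehyde and leaves the trisubstituted alkene alone, and the stabilised ylide then gives the E enone by Wittig olefination in the same flask, forming C7=C8.

Step 3
Reactants: 7 (3E,8E)-8-methyl-10-phenyldeca-3,8-dien-2-one
Product: 8 (4R,8E)-4,8-dimethyl-10-phenyldec-8-en-2-one
Conditions: MeMgBr (1.2 equiv), CuBr·SMe2 (5 mol %), Josiphos (6 mol %, the enantiomer that gives 8R), tBuOMe, -75 °C; aq. NH4Cl
Reagents that add atoms: methylmagnesium bromide C[Mg]Br
Why: In this copper-catalysed asymmetric conjugate addition of a Grignard reagent to an acyclic enone the ferrocenyl diphosphine on copper selects the enone face, so C8 is set by the ligand (both antipodes are sold), while the isolated alkene is inert.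

Step 4
Reactants: 8 (4R,8E)-4,8-dimethyl-10-phenyldec-8-en-2-one
Product: 9 trimethylsilyl enol ether of 8 on the methyl side, (4R,8E)-4,8-dimethyl-10-phenyl-2-(trimethylsilyloxy)deca-1,8-diene
Conditions: LiN(iPr)2 (1.1 equiv), Me3SiCl (present from the start), THF, -78 °C; Et3N, pentane, filtration
Reagents that add atoms: chlorotrimethylsilane C[Si](C)(C)Cl
Why: Kinetic deprotonation by the hindered amide takes place at the methyl group and not at the beta-branched C7 methylene, and the enolate is silylated on oxygen as it forms (silyl enol ether formation with internal quench), C8 being non-enolisable.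

Step 5
Reactants: 9 trimethylsilyl enol ether; 10 methyl pyruvate
Product: 12 methyl (2R,6R,10E)-2-hydroxy-2,6,10-trimethyl-4-oxo-12-phenyldodec-10-enoate, via aldol silyl ether 11 (not isolated)
Conditions: [Cu((R,R)-tBu-box)](OTf)2 (10 mol %; tBu-box = 2,2'-isopropylidenebis(4-tert-butyl-2-oxazoline)), THF, -78 °C; then 1 M HCl, THF, 0 °C
Reagents that add atoms: none
Why: In this enantioselective Mukaiyama aldol addition methyl pyruvate chelates the divalent copper bis(oxazoline) Lewis acid through both carbonyl oxygens, the tert-butyl groups screen one face of the ketone and the enol silane adds to the other, so C4 is set as R by the catalyst (the (R,R) ligand is chosen as the antipode of the one known to give S adducts with pyruvate) while C4–C5 forms, and dilute acid removes the transferred silyl group.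

Step 6
Reactants: 12 hydroxy keto ester
Product: 13 methyl (2R,6R,10E)-2-hydroxy-4,4-dimethoxy-2,6,10-trimethyl-12-phenyldodec-10-enoate
Conditions: HC(OMe)3 (5 equiv), MeOH, pyridinium p-toluenesulfonate (10 mol %), rt; Et3N, concentrate
Reagents that add atoms: trimethyl orthoformate COC(OC)OC; methanol CO
Why: Acid-catalysed ketalisation with the orthoester as water scavenger masks the C6 ketone, which removes the beta-hydroxy ketone (and with it retro-aldol and elimination) before any base is used, the tertiary alcohol next to the ester being unable to ionise.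

Step 7
Reactants: 13 hydroxy ketal ester
Product: 14 methyl (2R,6R,10E)-2-acetoxy-4,4-dimethoxy-2,6,10-trimethyl-12-phenyldodec-10-enoate
Conditions: Ac2O (5 equiv), Et3N, DMAP (1 equiv), CH2Cl2, rt to 40 °C
Reagents that add atoms: acetic anhydride CC(=O)OC(C)=O
Why: DMAP-catalysed acyl transfer (Steglich-type acylation) esterifies the hindered tertiary alcohol under basic conditions that the ketal tolerates.

Step 8
Reactants: 14 acetoxy ketal ester
Product: 15 (5R)-4-hydroxy-5-methyl-5-[(4R,8E)-2,2-dimethoxy-4,8-dimethyl-10-phenyldec-8-enyl]furan-2(5H)-one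
Conditions: LiN(SiMe3)2 (2.5 equiv), THF, -78 to 0 °C; cold aq. NaH2PO4/H3PO4 (pH 3), Et2O, 0 °C, fast; used at once
Reagents that add atoms: none
Why: In this Dieckmann condensation the acetate enolate attacks the neighbouring methyl ester (5-exo-trig) to form C2–C3 and the butanolide, the second equivalent of base pulls the equilibrium by deprotonating the tetronic acid, and the quaternary C4 cannot epimerise.

Step 9
Reactants: 15 ketal tetronic acid
Product: 17 bicyclic 6-methoxy-1,2-dioxan-3-ol lactone (3R,4R,6R,8R,12E), via methoxy hydroperoxide 16 (not isolated)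
Conditions: H2O2 (anhydrous, in Et2O, dried over MgSO4, 2 equiv), camphorsulfonic acid (10 mol %), Et2O, 0 °C to rt
Reagents that add atoms: hydrogen peroxide OO
Why: Ketal perhydrolysis exchanges one methoxy group for OOH through the C6 oxocarbenium ion, and the hydroperoxide then adds to the C3 carbonyl of the tetronic acid (6-exo-trig peroxyhemiketalisation); only the cis fusion is free of strain, so C3 follows C4, and under these reversible conditions the C3 hydroxyl and the C6 methoxy group should settle axial (the C6 anomer is of no consequence).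

Step 10
Reactants: 17 bicyclic methoxy peroxyketal lactone
Product: 18 C3 trimethylsilyl ether of 17
Conditions: N-methyl-N-(trimethylsilyl)trifluoroacetamide (3 equiv), CH2Cl2, rt; evaporate, quick filtration through silica
Reagents that add atoms: N-methyl-N-(trimethylsilyl)trifluoroacetamide CN(C(=O)C(F)(F)F)[Si](C)(C)C
Why: Silyl transfer from a neutral silylamide caps the hemiketal hydroxyl without an amine base, which would cause retro-addition to the tetronate, and no stereocentre is touched.

Step 11
Reactants: 18 C3 trimethylsilyl ether of the methoxy peroxyketal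
Product: 20 C3 trimethylsilyl ether of the target with C6–CH3 in place, via peroxycarbenium ion 19 (not isolated)
Conditions: MeTiCl3 (2.5 equiv; preformed from Me2Zn and TiCl4, 1:2, CH2Cl2, -30 °C), CH2Cl2, -78 to -50 °C; cold aq. NaHCO3
Reagents that add atoms: methyltitanium trichloride C[Ti](Cl)(Cl)Cl, made in the flask from dimethylzinc C[Zn]C and titanium tetrachloride Cl[Ti](Cl)(Cl)Cl
Why: Proposed new method: MeTiCl3 binds the most basic and least hindered oxygen, the C6 methoxy group, and removes it to leave the bicyclic peroxycarbenium ion 19 (C6=O1+), which takes a methyl group from the methyltitanate counter-ion within the ion pair; ionisation at C3 is not expected, because that carbon lies between the acyloxy-bearing C4 and the C2 methylene next to the lactone carbonyl and its oxygen is shielded by silicon. The closest known reaction types are the Lewis acid substitution of 3-alkoxy- and 3-acetoxy-1,2-dioxanes and 1,2-dioxolanes by silyl nucleophiles through peroxycarbenium ions (fully substituted peroxide carbons included), the methyltitanium substitution of ketals, and the methylaluminium substitution at the lactol carbon of trioxane peroxides with the O–O bond left intact. No ring is closed here, since the butanolide (step 8) and the dioxane (step 9) are already in place; the only bond made is C6–CH3. The new C6 centre is controlled by the substrate: the cis-fused lactone allows ion 19 one comfortable half-chair, with the C4 and C3 oxygens pseudoaxial (also the electrostatically preferred placement near the cationic centre) and the C4 methyl and C2 pseudoequatorial, and the axial, chair-forming approach then delivers CH3 syn to the small lactone oxygen and anti to the C3 oxygen, leaving the C7 chain equatorial (6R). Because the newcomer is told apart from the resident chain by its trajectory and not by its size, the near-equality of CH3 and CH2R does not matter. The step needs site selectivity (C6 over C3), facial selectivity at C6 and survival of the peroxide, which rest respectively on the electron-poor, silyl-shielded surroundings of C3, on the locked half-chair, and on a d0 methyl donor used at -78 °C that has no easy electron-transfer path to a dialkyl peroxide.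

Step 12
Reactants: 20 C3 trimethylsilyl ether of the target
Product: 21 target CNP0361739.2
Conditions: AcOH/THF/H2O (3:1:1), 0 °C to rt
Reagents that add atoms: none
Why: Mild acid hydrolysis of the trimethylsilyl ether frees the tertiary hemiketal hydroxyl, the dialkyl peroxide, lactone and alkene being stable to aqueous acetic acid, and base is avoided because it would open the hemiketal.

Compound list
1 | hex-5-yn-1-ol | C#CCCCCO | starting material
2 | benzyl bromide | BrCc1ccccc1 | starting material
3 | (E)-alkenyldimethylalane from 1, hydroxyl as its dimethylaluminium alkoxide | C/C(=C\[Al](C)C)CCCCO[Al](C)C | intermediate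
4 | (E)-5-methyl-7-phenylhept-5-en-1-ol | C/C(=C\Cc1ccccc1)CCCCO | intermediate
5 | 1-(triphenylphosphoranylidene)propan-2-one | CC(=O)C=P(c1ccccc1)(c1ccccc1)c1ccccc1 | starting material
6 | (E)-5-methyl-7-phenylhept-5-enal | C/C(=C\Cc1ccccc1)CCCC=O | intermediate
7 | (3E,8E)-8-methyl-10-phenyldeca-3,8-dien-2-one | C/C(=C\Cc1ccccc1)CCC/C=C/C(C)=O | intermediate
8 | (4R,8E)-4,8-dimethyl-10-phenyldec-8-en-2-one | C/C(=C\Cc1ccccc1)CCC[C@@H](C)CC(C)=O | intermediate
9 | (4R,8E)-4,8-dimethyl-10-phenyl-2-(trimethylsilyloxy)deca-1,8-diene | C/C(=C\Cc1ccccc1)CCC[C@@H](C)CC(=C)O[Si](C)(C)C | intermediate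
10 | methyl pyruvate | CC(=O)C(=O)OC | starting material
11 | methyl (2R,6R,10E)-2,6,10-trimethyl-4-oxo-12-phenyl-2-(trimethylsilyloxy)dodec-10-enoate | C/C(=C\Cc1ccccc1)CCC[C@@H](C)CC(=O)C[C@@](C)(O[Si](C)(C)C)C(=O)OC | intermediate
12 | methyl (2R,6R,10E)-2-hydroxy-2,6,10-trimethyl-4-oxo-12-phenyldodec-10-enoate | C/C(=C\Cc1ccccc1)CCC[C@@H](C)CC(=O)C[C@@](C)(O)C(=O)OC | intermediate
13 | methyl (2R,6R,10E)-2-hydroxy-4,4-dimethoxy-2,6,10-trimethyl-12-phenyldodec-10-enoate | C/C(=C\Cc1ccccc1)CCC[C@@H](C)CC(OC)(OC)C[C@@](C)(O)C(=O)OC | intermediate
14 | methyl (2R,6R,10E)-2-acetoxy-4,4-dimethoxy-2,6,10-trimethyl-12-phenyldodec-10-enoate | C/C(=C\Cc1ccccc1)CCC[C@@H](C)CC(OC)(OC)C[C@@](C)(OC(C)=O)C(=O)OC | intermediate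
15 | (5R)-4-hydroxy-5-methyl-5-[(4R,8E)-2,2-dimethoxy-4,8-dimethyl-10-phenyldec-8-enyl]furan-2(5H)-one | C/C(=C\Cc1ccccc1)CCC[C@@H](C)CC(OC)(OC)C[C@@]1(C)OC(=O)C=C1O | intermediate
16 | open-chain C6 methoxy hydroperoxide of 15 (both C6 epimers) | C/C(=C\Cc1ccccc1)CCC[C@@H](C)CC(OC)(OO)C[C@@]1(C)OC(=O)C=C1O | intermediate
17 | (3R,4R,6R,8R,12E) cis-fused 3-hydroxy-6-methoxy-1,2-dioxane butanolide; C3–OH cis to C4–CH3, C6–OMe axial and cis to the lactone oxygen, C6 carrying the (2R,6E)-2,6-dimethyl-8-phenyloct-6-enyl chain | C/C(=C\Cc1ccccc1)CCC[C@@H](C)C[C@]1(OC)C[C@@]2(C)OC(=O)C[C@@]2(O)OO1 | intermediate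
18 | C3 trimethylsilyl ether of 17 (3S by the sequence rule, same arrangement in space; 4R,6R,8R,12E) | C/C(=C\Cc1ccccc1)CCC[C@@H](C)C[C@]1(OC)C[C@@]2(C)OC(=O)C[C@@]2(O[Si](C)(C)C)OO1 | intermediate
19 | bicyclic peroxycarbenium ion, C6=O1+ (cation of 18 after loss of methoxide) | C/C(=C\Cc1ccccc1)CCC[C@@H](C)CC=1C[C@@]2(C)OC(=O)C[C@@]2(O[Si](C)(C)C)O[O+]=1 | intermediate
20 | C3 trimethylsilyl ether of the target (3S by the sequence rule; 4R,6R,8R,12E), C6–CH3 axial and cis to the lactone oxygen | C/C(=C\Cc1ccccc1)CCC[C@@H](C)C[C@]1(C)C[C@@]2(C)OC(=O)C[C@@]2(O[Si](C)(C)C)OO1 | intermediate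
21 | target CNP0361739.2, (3R,4R,6R,8R,12E) cis-fused 3-hydroxy-4,6-dimethyl-1,2-dioxane butanolide with the (2R,6E)-2,6-dimethyl-8-phenyloct-6-enyl chain on C6 | C/C(=C\Cc1ccccc1)CCC[C@@H](C)C[C@]1(C)C[C@@]2(C)OC(=O)C[C@@]2(O)OO1 | target

Total step count: 12
Longest linear sequence: 12 steps (1 to 21); 2, 5 and 10 are bought.

Steps most likely to fail

Step 11 (proposed new method). Several processes may intervene. Ionisation may take the endocyclic course (cleavage of C6–O1 instead of C6–OMe). The cation may lose a proton from C5 or C7 or undergo carbon-to-oxygen migration before it is methylated. Facial selectivity may erode if the half-chair is less biased than assumed. The Lewis acid may strip the silyl group, after which the hemiketal opens. The fallback uses known chemistry only, sets out from 12 and returns at 21. The C6 ketone of 12 is methylenated under non-basic Takai–Lombardo conditions (Zn, CH2Br2, TiCl4, THF) to the methylene hydroxy ester F1, which is acetylated (Ac2O, DMAP) to the methylene acetate F2 and closed by Dieckmann condensation (LiN(SiMe3)2) to the methylene tetronic acid F3. Mukaiyama–Isayama hydroperoxysilylation (Co(acac)2, O2, Et3SiH) then places a silylperoxy group on C6 in the Markovnikov sense, giving the triethylsilyl peroxide F4 with the C6 methyl already present. Desilylation with dilute acid lets the hydroperoxide close onto the C3 carbonyl to give 21 together with the C6 epimer F5, which is removed by chromatography. This path gives up control at C6 and has to be stopped at partial conversion so that the slower C12=C13 alkene is spared.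

Step 9. Both methoxy groups may be exchanged (geminal dihydroperoxide), ring closure may stay incomplete because the conjugated enol of the tetronic acid resists addition, or the acid may trigger rearrangement of the hydroperoxide. The fallback sets out from 15 and returns at 17. The ketal is hydrolysed on purpose (wet acetone, pyridinium p-toluenesulfonate) to the keto tetronic acid F6. As a 1,4-dicarbonyl compound this should take up H2O2 (urea–H2O2, catalytic acid) in the manner long known for 1,4-diketones to give the bicyclic dioxane-3,6-diol F7. Only its ionisable C6 hydroxyl is then exchanged for methoxy (MeOH, HC(OMe)3, catalytic acid), giving 17.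

Step 8. Acetyl transfer to the liberated methoxide (deacetylation) may outrun C-acylation at the hindered ester, and the dimethyl ketal may be hydrolysed or transketalised when the strongly acidic product is set free. The fallback sets out from 13, before acetylation, and returns at 15. A crossed Claisen condensation of the methyl ester with excess LiCH2CO2Et (from ethyl acetate and LiN(iPr)2, THF, -78 to 0 °C, one equivalent being spent on the hydroxyl) gives the hydroxy keto ester F8. Its tertiary alkoxide lactonises onto the ethyl ester (5-exo-trig) on warming, and the tetronic acid is isolated as in step 8.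

Further compounds
F1 | step 11 | methyl (2R,6R,10E)-2-hydroxy-2,6,10-trimethyl-4-methylene-12-phenyldodec-10-enoate | C/C(=C\Cc1ccccc1)CCC[C@@H](C)CC(=C)C[C@@](C)(O)C(=O)OC
F2 | step 11 | methyl (2R,6R,10E)-2-acetoxy-2,6,10-trimethyl-4-methylene-12-phenyldodec-10-enoate | C/C(=C\Cc1ccccc1)CCC[C@@H](C)CC(=C)C[C@@](C)(OC(C)=O)C(=O)OC
F3 | step 11 | (5R)-4-hydroxy-5-methyl-5-[(4R,8E)-4,8-dimethyl-2-methylene-10-phenyldec-8-enyl]furan-2(5H)-one | C/C(=C\Cc1ccccc1)CCC[C@@H](C)CC(=C)C[C@@]1(C)OC(=O)C=C1O
F4 | step 11 | C6 triethylsilylperoxy tetronic acid (both C6 epimers) | C/C(=C\Cc1ccccc1)CCC[C@@H](C)CC(C)(OO[Si](CC)(CC)CC)C[C@@]1(C)OC(=O)C=C1O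
F5 | step 11 | C6 epimer of the target | C/C(=C\Cc1ccccc1)CCC[C@@H](C)C[C@@]1(C)C[C@@]2(C)OC(=O)C[C@@]2(O)OO1
F6 | step 9 | (5R)-4-hydroxy-5-methyl-5-[(4R,8E)-4,8-dimethyl-2-oxo-10-phenyldec-8-enyl]furan-2(5H)-one | C/C(=C\Cc1ccccc1)CCC[C@@H](C)CC(=O)C[C@@]1(C)OC(=O)C=C1O
F7 | step 9 | bicyclic 3,6-dihydroxy-1,2-dioxane butanolide (C6 anomers) | C/C(=C\Cc1ccccc1)CCC[C@@H](C)CC1(O)C[C@@]2(C)OC(=O)C[C@@]2(O)OO1
F8 | step 8 | ethyl (4R,8R,12E)-4-hydroxy-6,6-dimethoxy-4,8,12-trimethyl-3-oxo-14-phenyltetradec-12-enoate | C/C(=C\Cc1ccccc1)CCC[C@@H](C)CC(OC)(OC)C[C@@](C)(O)C(=O)CC(=O)OCC
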